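**Retrosynthetic overview** (lignan labels: ring A–C7–C8(C9)–C8'(C9')–C7'–ring B; C7–O–C9' is the oxolane)
1. Target 27 ⇐ tris-silyl ether 26; the oxolane (formed last) ⇐ triol 24 by attack of the C7 hydroxyl on a primary C9' tosylate, so the C7–O bond is never broken and the 2,3-cis relation is kept.
2. Triol 24 ⇐ β-keto lactone 22: chelation-controlled Zn(BH4)2 reduction sets C7', then LiBH4 opens the lactone.
3. 22 ⇐ late coupling of lactone 14 (ring A plus the C4 core) with Weinreb amide 20 (ring B) by C-acylation of the lactone enolate; this sets C8' trans to C8.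
4. 14 ⇐ MgCl2-catalysed anti-aldol/lactonisation of succinyl oxazolidinone 9 with aldehyde 5; the γ-butyrolactone is the first ring formed and carries C7 and C8.
5. 5 and 20 ⇐ guaiacol 2 ⇐ catechol 1 by two separate branches; 9 ⇐ succinic anhydride 6.

Assumption: the recoverable auxiliary (S)-4-benzyl-2-oxazolidinone is treated as a reagent, not as a starting material.

**Step 1**
Reactants: 1 catechol
Product: 2 guaiacol (2-methoxyphenol)
Conditions: MeI (1.0 equiv), K2CO3, acetone, reflux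
Reagents that add atoms: iodomethane (CI)
Why: Williamson mono-O-methylation of the catechol monoanion with one equivalent of MeI; veratrole and unreacted catechol are removed by base extraction and distillation.

**Step 2**
Reactants: 2 guaiacol
Product: 4 vanillin, via 4-hydroxy-3-methoxymandelic acid 3 (not isolated)
Conditions: OHC–CO2H, NaOH, H2O, 25 °C; then CuSO4 (cat.), air, NaOH, 95 °C; then H2SO4 to pH 3
Reagents that add atoms: glyoxylic acid (O=CC(O)=O)
Why: Electrophilic aromatic hydroxyalkylation of the guaiacolate para to the phenoxide oxygen, then copper-catalysed aerobic oxidative decarboxylation of the mandelate (the technical vanillin process).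

**Step 3**
Reactants: 4 vanillin
Product: 5 3-methoxy-4-(triisopropylsilyloxy)benzaldehyde
Conditions: i-Pr3SiCl, imidazole, DMF, 23 °C
Reagents that add atoms: chlorotriisopropylsilane (CC(C)[Si](Cl)(C(C)C)C(C)C)
Why: Imidazole-promoted O-silylation of the phenol gives a robust aryl silyl ether that survives bases, hydrides and mild acid.

**Step 4**
Reactants: 6 succinic anhydride
Product: 7 4-methoxy-4-oxobutanoic acid (monomethyl succinate)
Conditions: MeOH, reflux
Reagents that add atoms: methanol (CO)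
Why: Alcoholysis (ring opening) of the cyclic anhydride stops cleanly at the half ester.

**Step 5**
Reactants: 7 monomethyl succinate
Product: 9 methyl 4-[(4S)-4-benzyl-2-oxooxazolidin-3-yl]-4-oxobutanoate, via mixed pivalic anhydride 8 (not isolated)
Conditions: t-BuCOCl, Et3N, THF, −20 °C; then (S)-4-benzyl-2-oxazolidinone, LiCl, −20 → 23 °C
Reagents that add atoms: (S)-4-benzyl-2-oxazolidinone (O=C1N[C@@H](Cc2ccccc2)CO1)
Why: N-acylation of the auxiliary through the mixed anhydride, which is attacked at its less hindered succinyl carbonyl under LiCl/Et3N activation.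

**Step 6**
Reactants: 9 succinyl oxazolidinone; 5 3-methoxy-4-(triisopropylsilyloxy)benzaldehyde
Product: 12 (4S)-4-benzyl-3-{[(2S,3R)-2-[3-methoxy-4-(triisopropylsilyloxy)phenyl]-5-oxotetrahydrofuran-3-yl]carbonyl}oxazolidin-2-one (2,3-cis), via O-silyl aldol adduct 10 (not isolated), via hydroxy ester 11 (not isolated)
Conditions: MgCl2 (0.2 equiv), Et3N, Me3SiCl, EtOAc, 23 °C; then 1 M HCl, THF, 23 °C; then PPTS (cat.), PhMe, 50 °C
Reagents that add atoms: none
Why: Evans-type MgCl2-catalysed anti-aldol, in which the magnesium-chelated Z-enolate adds to the aldehyde on the face away from the benzyl group through a boat transition state to set C7 (S) and C8 anti to it; after desilylation the C7 hydroxyl lactonises onto the methyl ester to give the cis γ-lactone.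

**Step 7**
Reactants: 12 lactone imide
Product: 13 (4S,5S)-4-(hydroxymethyl)-5-[3-methoxy-4-(triisopropylsilyloxy)phenyl]dihydrofuran-2(3H)-one
Conditions: NaBH4, THF–H2O (4:1), 0 → 23 °C
Reagents that add atoms: none
Why: Chemoselective borohydride reduction of the activated exocyclic imide carbonyl to the primary alcohol with release of the auxiliary; the γ-lactone reacts far more slowly and no stereocentre is touched.

**Step 8**
Reactants: 13 lactone alcohol
Product: 14 (4S,5S)-5-[3-methoxy-4-(triisopropylsilyloxy)phenyl]-4-[(triisopropylsilyloxy)methyl]dihydrofuran-2(3H)-one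
Conditions: i-Pr3SiOTf, 2,6-lutidine, CH2Cl2, −78 → 0 °C
Reagents that add atoms: triisopropylsilyl triflate (CC(C)[Si](OS(=O)(=O)C(F)(F)F)(C(C)C)C(C)C)
Why: Fast O-silylation under non-nucleophilic conditions caps the C9 hydroxyl before it can translactonise and keeps C9 distinct from C9' later.

**Step 9**
Reactants: 2 guaiacol
Product: 15 4-bromo-2-methoxyphenol
Conditions: NBS, MeCN, 0 °C
Reagents that add atoms: N-bromosuccinimide (O=C1CCC(=O)N1Br)
Why: Electrophilic aromatic bromination occurs para to the free hydroxyl, the stronger director.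

**Step 10**
Reactants: 15 4-bromo-2-methoxyphenol
Product: 16 (4-bromo-2-methoxyphenoxy)triisopropylsilane
Conditions: i-Pr3SiCl, imidazole, DMF, 23 °C
Reagents that add atoms: chlorotriisopropylsilane (CC(C)[Si](Cl)(C(C)C)C(C)C)
Why: O-silylation of the phenol removes the acidic proton before metalation.

**Step 11**
Reactants: 16 aryl bromide
Product: 18 3-methoxy-4-(triisopropylsilyloxy)benzoic acid, via aryllithium 17 (not isolated)
Conditions: n-BuLi, THF, −78 °C; then CO2; then 1 M HCl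
Reagents that add atoms: carbon dioxide (O=C=O)
Why: Bromine–lithium exchange followed by carboxylation of the aryllithium installs the future C7' carbon.

**Step 12**
Reactants: 18 benzoic acid
Product: 20 N,3-dimethoxy-N-methyl-4-(triisopropylsilyloxy)benzamide, via acyl imidazole 19 (not isolated)
Conditions: CDI, CH2Cl2, 23 °C; then MeNH(OMe)·HCl, 23 °C
Reagents that add atoms: N,O-dimethylhydroxylamine hydrochloride (CNOC.Cl)
Why: Carbonyldiimidazole activation and aminolysis give the Weinreb amide, an acyl donor that stops at the ketone stage.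

**Step 13**
Reactants: 14 silyl-protected lactone; 20 Weinreb amide
Product: 22 (3S,4S,5S)-3-[3-methoxy-4-(triisopropylsilyloxy)benzoyl]-5-[3-methoxy-4-(triisopropylsilyloxy)phenyl]-4-[(triisopropylsilyloxy)methyl]dihydrofuran-2(3H)-one, via lithium enolate 21 (not isolated)
Conditions: LiN(SiMe3)2 (1.1 equiv), THF, −78 °C; then 20, −78 → −20 °C; then AcOH
Reagents that add atoms: none
Why: Crossed Claisen C-acylation of the lactone enolate, whose chelated tetrahedral adduct with the Weinreb amide prevents over-reaction; the acyl group enters anti to the C4 and C5 substituents and the acidic C3–H equilibrates, so C8' ends trans to C8.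

**Step 14**
Reactants: 22 β-keto lactone
Product: 24 (1S,2R,3S,4S)-2-(hydroxymethyl)-1,4-bis[3-methoxy-4-(triisopropylsilyloxy)phenyl]-3-[(triisopropylsilyloxy)methyl]butane-1,4-diol, via syn-hydroxy lactone 23 (not isolated)
Conditions: Zn(BH4)2, Et2O–CH2Cl2, −78 → −20 °C; then LiBH4, MeOH, THF, 0 → 23 °C; then aq. NH4Cl
Reagents that add atoms: none
Why: Chelation-controlled reduction in which zinc bridges the ketone and lactone carbonyls and hydride attacks the face opposite ring carbon C8 to give the syn (7'S) carbinol; LiBH4 then reduces the lactone to the 1,4-diol.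

**Step 15**
Reactants: 24 triol
Product: 26 (S)-[3-methoxy-4-(triisopropylsilyloxy)phenyl]{(3R,4S,5S)-5-[3-methoxy-4-(triisopropylsilyloxy)phenyl]-4-[(triisopropylsilyloxy)methyl]tetrahydrofuran-3-yl}methanol, via primary tosylate 25 (not isolated)
Conditions: TsCl (1.1 equiv), pyridine, 0 → 23 °C; then 50 °C
Reagents that add atoms: none
Why: Selective sulfonylation of the only primary hydroxyl, then 5-exo-tet intramolecular Williamson etherification by the C7 hydroxyl (oxetane closure by the C7' hydroxyl is much slower); no stereocentre takes part, so the aryl group stays cis to C9.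

**Step 16**
Reactants: 26 tris-silyl ether
Product: 27 (S)-(4-hydroxy-3-methoxyphenyl)[(3R,4S,5S)-5-(4-hydroxy-3-methoxyphenyl)-4-(hydroxymethyl)tetrahydrofuran-3-yl]methanol (target)
Conditions: Bu4NF, AcOH, THF, 0 → 23 °C
Reagents that add atoms: none
Why: Buffered fluoride desilylation removes both aryl and the alkyl silyl ethers without ionising the benzylic alcohol or the benzylic ether.

**Compound list**
1 | catechol | Oc1ccccc1O | starting material
2 | guaiacol | COc1ccccc1O | intermediate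
3 | 4-hydroxy-3-methoxymandelic acid (racemic) | COc1cc(C(O)C(O)=O)ccc1O | intermediate
4 | vanillin | COc1cc(C=O)ccc1O | intermediate
5 | 3-methoxy-4-(triisopropylsilyloxy)benzaldehyde | COc1cc(C=O)ccc1O[Si](C(C)C)(C(C)C)C(C)C | intermediate
6 | succinic anhydride | O=C1CCC(=O)O1 | starting material
7 | 4-methoxy-4-oxobutanoic acid | COC(=O)CCC(O)=O | intermediate
8 | 4-methoxy-4-oxobutanoic pivalic anhydride | COC(=O)CCC(=O)OC(=O)C(C)(C)C | intermediate
9 | methyl 4-[(4S)-4-benzyl-2-oxooxazolidin-3-yl]-4-oxobutanoate | COC(=O)CCC(=O)N1[C@@H](Cc2ccccc2)COC1=O | intermediate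
10 | methyl (3R,4S)-3-{[(4S)-4-benzyl-2-oxooxazolidin-3-yl]carbonyl}-4-[3-methoxy-4-(triisopropylsilyloxy)phenyl]-4-(trimethylsilyloxy)butanoate | C[Si](C)(C)O[C@H](c1ccc(O[Si](C(C)C)(C(C)C)C(C)C)c(OC)c1)[C@@H](CC(=O)OC)C(=O)N2[C@@H](Cc3ccccc3)COC2=O | intermediate
11 | methyl (3R,4S)-3-{[(4S)-4-benzyl-2-oxooxazolidin-3-yl]carbonyl}-4-hydroxy-4-[3-methoxy-4-(triisopropylsilyloxy)phenyl]butanoate | O[C@H](c1ccc(O[Si](C(C)C)(C(C)C)C(C)C)c(OC)c1)[C@@H](CC(=O)OC)C(=O)N2[C@@H](Cc3ccccc3)COC2=O | intermediate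
12 | (4S)-4-benzyl-3-{[(2S,3R)-2-[3-methoxy-4-(triisopropylsilyloxy)phenyl]-5-oxotetrahydrofuran-3-yl]carbonyl}oxazolidin-2-one | O=C1O[C@H](c2ccc(O[Si](C(C)C)(C(C)C)C(C)C)c(OC)c2)[C@@H](C1)C(=O)N3[C@@H](Cc4ccccc4)COC3=O | intermediate
13 | (4S,5S)-4-(hydroxymethyl)-5-[3-methoxy-4-(triisopropylsilyloxy)phenyl]dihydrofuran-2(3H)-one | O=C1O[C@H](c2ccc(O[Si](C(C)C)(C(C)C)C(C)C)c(OC)c2)[C@@H](C1)CO | intermediate
14 | (4S,5S)-5-[3-methoxy-4-(triisopropylsilyloxy)phenyl]-4-[(triisopropylsilyloxy)methyl]dihydrofuran-2(3H)-one | O=C1O[C@H](c2ccc(O[Si](C(C)C)(C(C)C)C(C)C)c(OC)c2)[C@@H](C1)CO[Si](C(C)C)(C(C)C)C(C)C | intermediate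
15 | 4-bromo-2-methoxyphenol | COc1cc(Br)ccc1O | intermediate
16 | (4-bromo-2-methoxyphenoxy)triisopropylsilane | COc1cc(Br)ccc1O[Si](C(C)C)(C(C)C)C(C)C | intermediate
17 | [3-methoxy-4-(triisopropylsilyloxy)phenyl]lithium | [Li]c1ccc(O[Si](C(C)C)(C(C)C)C(C)C)c(OC)c1 | intermediate
18 | 3-methoxy-4-(triisopropylsilyloxy)benzoic acid | COc1cc(C(O)=O)ccc1O[Si](C(C)C)(C(C)C)C(C)C | intermediate
19 | 1-[3-methoxy-4-(triisopropylsilyloxy)benzoyl]imidazole | COc1cc(C(=O)n2ccnc2)ccc1O[Si](C(C)C)(C(C)C)C(C)C | intermediate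
20 | N,3-dimethoxy-N-methyl-4-(triisopropylsilyloxy)benzamide | COc1cc(C(=O)N(C)OC)ccc1O[Si](C(C)C)(C(C)C)C(C)C | intermediate
21 | lithium enolate of lactone 14 | [Li]OC1=C[C@@H](CO[Si](C(C)C)(C(C)C)C(C)C)[C@@H](c2ccc(O[Si](C(C)C)(C(C)C)C(C)C)c(OC)c2)O1 | intermediate
22 | (3S,4S,5S)-3-[3-methoxy-4-(triisopropylsilyloxy)benzoyl]-5-[3-methoxy-4-(triisopropylsilyloxy)phenyl]-4-[(triisopropylsilyloxy)methyl]dihydrofuran-2(3H)-one | COc1cc(C(=O)[C@H]2C(=O)O[C@H](c3ccc(O[Si](C(C)C)(C(C)C)C(C)C)c(OC)c3)[C@@H]2CO[Si](C(C)C)(C(C)C)C(C)C)ccc1O[Si](C(C)C)(C(C)C)C(C)C | intermediate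
23 | (3S,4S,5S)-3-{(S)-hydroxy[3-methoxy-4-(triisopropylsilyloxy)phenyl]methyl}-5-[3-methoxy-4-(triisopropylsilyloxy)phenyl]-4-[(triisopropylsilyloxy)methyl]dihydrofuran-2(3H)-one | COc1cc([C@@H](O)[C@H]2C(=O)O[C@H](c3ccc(O[Si](C(C)C)(C(C)C)C(C)C)c(OC)c3)[C@@H]2CO[Si](C(C)C)(C(C)C)C(C)C)ccc1O[Si](C(C)C)(C(C)C)C(C)C | intermediate
24 | (1S,2R,3S,4S)-2-(hydroxymethyl)-1,4-bis[3-methoxy-4-(triisopropylsilyloxy)phenyl]-3-[(triisopropylsilyloxy)methyl]butane-1,4-diol | COc1cc([C@@H](O)[C@@H](CO)[C@@H](CO[Si](C(C)C)(C(C)C)C(C)C)[C@H](O)c2ccc(O[Si](C(C)C)(C(C)C)C(C)C)c(OC)c2)ccc1O[Si](C(C)C)(C(C)C)C(C)C | intermediate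
25 | primary (C9') p-toluenesulfonate of triol 24 | COc1cc([C@@H](O)[C@@H](COS(=O)(=O)c2ccc(C)cc2)[C@@H](CO[Si](C(C)C)(C(C)C)C(C)C)[C@H](O)c3ccc(O[Si](C(C)C)(C(C)C)C(C)C)c(OC)c3)ccc1O[Si](C(C)C)(C(C)C)C(C)C | intermediate
26 | (S)-[3-methoxy-4-(triisopropylsilyloxy)phenyl]{(3R,4S,5S)-5-[3-methoxy-4-(triisopropylsilyloxy)phenyl]-4-[(triisopropylsilyloxy)methyl]tetrahydrofuran-3-yl}methanol | COc1cc([C@@H](O)[C@H]2CO[C@H](c3ccc(O[Si](C(C)C)(C(C)C)C(C)C)c(OC)c3)[C@@H]2CO[Si](C(C)C)(C(C)C)C(C)C)ccc1O[Si](C(C)C)(C(C)C)C(C)C | intermediate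
27 | (S)-(4-hydroxy-3-methoxyphenyl)[(3R,4S,5S)-5-(4-hydroxy-3-methoxyphenyl)-4-(hydroxymethyl)tetrahydrofuran-3-yl]methanol | COc1cc([C@@H](O)[C@H]2CO[C@H](c3ccc(O)c(OC)c3)[C@@H]2CO)ccc1O | target

**Totals**
Total step count: 16.
Longest linear sequence: 10 steps (1, 2, 3, 6, 7, 8, 13, 14, 15, 16, from catechol 1). The ring B branch (1, 9, 10, 11, 12) and the succinate branch (4, 5) run in parallel.

**Steps most likely to fail, with fallbacks**

Step 6. The risks are the level and sense of anti selectivity with an ester-bearing imide and an electron-rich aldehyde, and closure to the strained cis lactone. The fallback sets out from 9 and comes back at 12. The sodium enolate of 9 (NaN(SiMe3)2, THF, −78 °C) is C-acylated on the face away from the benzyl group with acyl imidazole 19 (made from 18 as in step 12) to give β-keto imide F1, whose C8 centre is fixed by the auxiliary. Non-chelating Felkin–Anh reduction with KBH(s-Bu)3 (THF, −78 °C) then gives the anti hydroxy ester 11, which PPTS closes to 12.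

Step 13. The risk is slow C-acylation of a hindered enolate by an electron-rich amide, with lactone self-condensation competing. The fallback sets out from 14 and comes back at 22. Enolate 21 is added at −78 °C to aldehyde 5 (aldol addition, trans to the C4 substituent), giving 23 mixed with its C7' epimer, anti-hydroxy lactone F2. The mixture is oxidised with Dess–Martin periodinane (CH2Cl2, 23 °C) to 22.

Step 14. The risk is incomplete chelation control at C7'. The fallback sets out from 22 and comes back at 26. Ketone and lactone are reduced without control (LiBH4, THF–MeOH) to 24 together with its C7' epimer, epi-triol F3. The mixture is cyclised as in step 15, through 25 and epi-tosylate F4, to 26 together with epi-alcohol F5. MnO2 (CH2Cl2) converts both alcohols into the single aryl ketone F6. LiBH(s-Bu)3 (THF, −78 °C) then reduces F6 under Felkin–Anh control, with ring carbon C8 as the large substituent and no second carbonyl left to chelate; this is expected to give 26 from both epimers.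

**Further compounds**
F1 | step 6 | methyl (3R)-3-{[(4S)-4-benzyl-2-oxooxazolidin-3-yl]carbonyl}-4-[3-methoxy-4-(triisopropylsilyloxy)phenyl]-4-oxobutanoate | O=C(c1ccc(O[Si](C(C)C)(C(C)C)C(C)C)c(OC)c1)[C@@H](CC(=O)OC)C(=O)N2[C@@H](Cc3ccccc3)COC2=O
F2 | step 13 | (3S,4S,5S)-3-{(R)-hydroxy[3-methoxy-4-(triisopropylsilyloxy)phenyl]methyl}-5-[3-methoxy-4-(triisopropylsilyloxy)phenyl]-4-[(triisopropylsilyloxy)methyl]dihydrofuran-2(3H)-one | COc1cc([C@H](O)[C@H]2C(=O)O[C@H](c3ccc(O[Si](C(C)C)(C(C)C)C(C)C)c(OC)c3)[C@@H]2CO[Si](C(C)C)(C(C)C)C(C)C)ccc1O[Si](C(C)C)(C(C)C)C(C)C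
F3 | step 14 | (1R,2R,3S,4S)-2-(hydroxymethyl)-1,4-bis[3-methoxy-4-(triisopropylsilyloxy)phenyl]-3-[(triisopropylsilyloxy)methyl]butane-1,4-diol | COc1cc([C@H](O)[C@@H](CO)[C@@H](CO[Si](C(C)C)(C(C)C)C(C)C)[C@H](O)c2ccc(O[Si](C(C)C)(C(C)C)C(C)C)c(OC)c2)ccc1O[Si](C(C)C)(C(C)C)C(C)C
F4 | step 14 | primary p-toluenesulfonate of epi-triol F3 | COc1cc([C@H](O)[C@@H](COS(=O)(=O)c2ccc(C)cc2)[C@@H](CO[Si](C(C)C)(C(C)C)C(C)C)[C@H](O)c3ccc(O[Si](C(C)C)(C(C)C)C(C)C)c(OC)c3)ccc1O[Si](C(C)C)(C(C)C)C(C)C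
F5 | step 14 | (R)-[3-methoxy-4-(triisopropylsilyloxy)phenyl]{(3R,4S,5S)-5-[3-methoxy-4-(triisopropylsilyloxy)phenyl]-4-[(triisopropylsilyloxy)methyl]tetrahydrofuran-3-yl}methanol | COc1cc([C@H](O)[C@H]2CO[C@H](c3ccc(O[Si](C(C)C)(C(C)C)C(C)C)c(OC)c3)[C@@H]2CO[Si](C(C)C)(C(C)C)C(C)C)ccc1O[Si](C(C)C)(C(C)C)C(C)C
F6 | step 14 | [3-methoxy-4-(triisopropylsilyloxy)phenyl]{(3R,4S,5S)-5-[3-methoxy-4-(triisopropylsilyloxy)phenyl]-4-[(triisopropylsilyloxy)methyl]tetrahydrofuran-3-yl}methanone | COc1cc(C(=O)[C@H]2CO[C@H](c3ccc(O[Si](C(C)C)(C(C)C)C(C)C)c(OC)c3)[C@@H]2CO[Si](C(C)C)(C(C)C)C(C)C)ccc1O[Si](C(C)C)(C(C)C)C(C)C
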